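Assumption: the (R)-configured binaphthyl phosphoric acid is taken to give the (2S,4S) adduct. The sense of induction cannot be derived with certainty for this substrate pair; should the first adduct prove antipodal, the (S)-catalyst is used and nothing else changes.

## The problem

Compound 17 is a (2S)-flavanone. Ring A is a phloroglucinol nucleus (5,7-dihydroxy, 6,8-diprenyl, every position substituted) fused through C4a–C8a to the dihydropyranone ring C. C2 of ring C carries ring B, a 4-hydroxy-3-methoxy-5-prenylphenyl group.

C2 is the only stereocentre, so no resident centre can direct it. It must come from a catalyst, or from a temporary neighbour that is made with it and erased later. It is also fragile: it is benzylic, bears the aryl ether oxygen O1, lies β to the C4 carbonyl and para to a free phenol. Base therefore opens ring C by retro-oxa-Michael reaction, and acid can ionise C2–O1; either event destroys the configuration.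

The three prenyl groups rule out hydrogenation, strong electrophiles and hot protic or Lewis acid, which cyclise an ortho-prenylphenol to a 2,2-dimethylchroman. The electron-rich phenols rule out unselective oxidants. Ring A is hexasubstituted, so its pattern is best set by the symmetry of a phloroglucinol and not by late regioselective chemistry.

The feature that opens a short route is that O1–C8a–C4a–C4 is a four-atom unit spanning two ortho positions of ring A, which is the heterodiene of an ortho-quinone methide. C2–C3 with ring B attached is a 4-hydroxystyrene. C4 is a benzylic carbon on the phloroglucinol ring, so it can carry an alkoxy group while ring C forms and be oxidised to the ketone afterwards.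

## Retrosynthesis

**17 to 16.** No skeletal bond is cut; the phenols at C5 and C7 are masked as methoxymethyl (MOM) ethers in 16. The mask is needed earlier: the ring A aldehyde may offer only one free phenol to the methide-forming step. MOM is chosen because acid methanolysis is the established way to unmask prenylated 5,7-dihydroxyflavanones and uses no base. Benzyl ethers (hydrogenolysis or boron halides) and silyl ethers (basic fluoride) suit the prenyl groups or C2 less well. The forward step must cleave two aryl acetals without closing a prenyl group onto a neighbouring phenol.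

**16 to 15 to 14.** The C4 carbonyl of 16 is taken back to the carbinol 15 and this to the C4 methyl ether 14. This change of oxidation level is what permits the next cut, because a C4 ether carbon is the terminus of an ortho-quinone methide. As a bonus, C2 is not β to a carbonyl in 14 or 15, so ring opening by retro-oxa-Michael reaction cannot occur while ring C is made. The forward steps must solvolyse C4–OMe through the ring A-stabilised cation faster than C2–O1 ionises, and oxidise the carbinol without touching the ring B phenol or three alkenes. C4 may be a mixture, since it ends as a carbonyl carbon.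

**14 to 4 and 11.** O1–C2 and C3–C4 are cut together in a retro-[4+2]. This gives the ring A salicylaldehyde 4, whose formyl carbon is C4, and the ring B hydroxystyrene 11, whose vinyl group is C2–C3. The forward reaction passes through acetal 12 and the methoxy ortho-quinone methide 13.

- Cutting O1–C2 alone leads to a 2′-hydroxychalcone, whose enantioselective oxa-Michael closure is poorly developed when no extra activating group is present.
- Cutting C2–C3 or C4a–C5 alone leads to longer precursors (see the alternatives below).
- The double cut is the most convergent: two fragments of similar size, each a few steps from a commodity aromatic aldehyde, and one catalytic step forms the ring, both bonds and C2.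

The forward step needs acetal formation and ionisation under an acid mild enough for MOM and prenyl groups, reaction at the vinyl group only, and face selectivity passed on by the chiral phosphate.

**4 to 3 to 1 and 2.** The MOM ethers of 4 are removed to give 3, and the two aryl–CH2 bonds to the prenyl groups are cut to give 2,4,6-trihydroxybenzaldehyde 1 and prenyl bromide 2. In 1 the formyl group fills one of three equivalent nuclear positions, so phenoxide C-alkylation can only reach the two carbons that become C6 and C8, and 3 is symmetric. The phenol hydrogen-bonded to the formyl oxygen is the slowest to etherify, which singles out the future O1. The forward steps must stop at double C-prenylation and at the bis-ether.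

**11 to 10 to 8 to 7 to 5 and 6.** The vinyl C=C of 11 is cut to aldehyde 10 (Wittig). The aryl–prenyl bond of 10 is traced through the ortho-dienone 9 to the 1,1-dimethylallyl ether 8 (aromatic Claisen), 8 to alkyne 7, and 7 to vanillin 5 and the tertiary propargylic chloride 6. Direct C-prenylation of 5 is unselective, whereas this sequence delivers prenyl to the one free ortho position. The formyl group is kept until last because a vinyl group would not survive the semi-hydrogenation and the heating.

## Roads not taken

Alternative 1: The cut is at C4–C4a and O1–C8a, so ring A enters as an aryne and ring C is closed later at O1–C2. In the forward key step CsF removes the silyl and triflate groups of the hexasubstituted aryl triflate A1. The carboxylate oxygen of the (R)-β-silyloxy acid A2 adds to the future C8a, and the aryl anion takes the acyl carbon at the future C4a, giving the ortho-hydroxyaryl ketone A3.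
- Merits: the C5 alkoxy group should steer the oxygen to the distal aryne carbon. The carbinol centre of A2 can be set by a well-established asymmetric acetate aldol addition or β-keto ester reduction. The ketone oxidation level is reached directly.
- Weak points: A1 needs a long synthesis on a fully substituted arene. The aryne is hindered at both termini and has allylic hydrogens of a prenyl group within reach for an ene reaction. Basic fluoride can eliminate the β-silyloxy group of A3 and destroy the stereocentre. No ring closes in the key step. The later closure activates a para-alkoxybenzylic carbinol, which tends to ionise and lose configuration. The ring B phenol also needs a protecting group.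
- Comparison: the stereocentre is made by a more reliable method than in the chosen plan, and this is a real advantage. The chosen plan sets against it much shorter fragment syntheses and a key step that closes ring C, so C2 never becomes an activated benzylic leaving group.

Alternative 2: The cut is at C2–C3. The precursor is the 4-methylidene-1,3-benzodioxine A4, an acetal of the ring B aldehyde whose exocyclic enol ether requires methylenation of a hindered ester carbonyl with Cp2TiMe2. In the forward key step a chiral methylaluminium 3,3′-disubstituted binaphtholate (trivalent aluminium; enantiomer as required for the (2S) product) ionises the acetal C2–O bond. The aluminium enolate then recloses through carbon on the oxocarbenium, forming C2–C3 and ring C in the tri-MOM flavanone A5.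
- Merits: the flavanone oxidation level is reached in the key step, so only a deprotection remains. The racemic acetal centre of A4 is ionised, so the process is stereoconvergent in principle.
- Weak points: the chiral ligand sits on the enolate oxygen, far from a freely rotating oxocarbenium, and enantiocontrol of this rearrangement by a chiral Lewis acid has little basis. The aluminium reagent is stoichiometric and strongly Lewis acidic, in the presence of three MOM acetals and three prenyl groups. A5 can reopen under the Lewis acid and racemise.
- Comparison: this road is better in step count after the key step and in avoiding the C4 redox detour. The chosen plan sets against it substoichiometric, hydrogen-bond-organised stereocontrol of a kind known for hydroxystyrenes, and an acid mild enough for the protecting groups.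

Alternative 3: The cut is at C4a–C5, so ring A is built last on the (S)-dihydropyranone A6, which carries a doubly prenylated 3-oxo ester chain at the future C8a. In the forward key step Mg(OMe)2 enolises the chain. The nucleophilic α-carbon of the vinylogous ester (C4a) is acylated by the terminal ester, and the new ring enolises to the 5,7-dihydroxy arene of A7.
- Merits: it mirrors polyketide biosynthesis. Both ring A prenyl groups are placed by alkylating an acyclic dicarbonyl chain, which avoids the statistical C-prenylation of a phloroglucinol. A7 is one deprotection from 17 with the ketone in place. C2 of A6 can be set by a well-developed catalytic asymmetric hetero-Diels–Alder reaction.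
- Weak points: A6 is long to assemble and exists as tautomer and diastereomer mixtures. Under the magnesium alkoxide, C2–O1 is β to the enone carbonyl and can open, more easily so with the electron-rich ring B. Closure through oxygen to a pyranone competes with C-acylation.
- Comparison: prenyl regiochemistry and final oxidation level are inherent here, which the chosen plan cannot match in step 1. The chosen plan sets against it ten steps in all from cheap aromatics and a stereocentre that never meets base.

Key step: step 7

## Route

Step 1
Reactants: 1 2,4,6-trihydroxybenzaldehyde; 2 prenyl bromide (1-bromo-3-methylbut-2-ene)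
Product: 3 2,4,6-trihydroxy-3,5-bis(3-methylbut-2-en-1-yl)benzaldehyde
Conditions: 2 (2.1 equiv), 10% aq KOH, 0 °C to rt; then dilute HCl, chromatography
Reagents that add atoms: none
Why: Phenoxide C-alkylation of a formylphloroglucinol with an allylic bromide, as used for diprenylated acylphloroglucinols; the formyl group blocks one nuclear position, so the two equivalent free carbons are alkylated. Mono-, O- and geminally dialkylated by-products are expected and are removed by chromatography.

Step 2
Reactants: 3 2,4,6-trihydroxy-3,5-bis(3-methylbut-2-en-1-yl)benzaldehyde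
Product: 4 2-hydroxy-4,6-bis(methoxymethoxy)-3,5-bis(3-methylbut-2-en-1-yl)benzaldehyde
Conditions: MOMCl (2.3 equiv), K2CO3, acetone, 0 °C to rt
Reagents that add atoms: chloromethyl methyl ether, COCCl
Why: Williamson-type O-alkylation of the phenoxides; once one ortho phenol is etherified, the other is locked in a hydrogen bond to the formyl oxygen and stays free. Because 3 is symmetric, only one bis-ether can form.

Step 3
Reactants: 5 vanillin (4-hydroxy-3-methoxybenzaldehyde); 6 3-chloro-3-methylbut-1-yne
Product: 7 3-methoxy-4-[(2-methylbut-3-yn-2-yl)oxy]benzaldehyde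
Conditions: 6 (1.8 equiv), K2CO3, KI (cat.), CuI (cat.), acetone, 55 °C (sealed)
Reagents that add atoms: none
Why: Copper-assisted O-alkylation of a phenoxide with a tertiary propargylic chloride, which proceeds through the copper acetylide so that the hindered tertiary ether can form. Acidic, electron-poor phenols such as 5 are the best substrates.

Step 4
Reactants: 7 3-methoxy-4-[(2-methylbut-3-yn-2-yl)oxy]benzaldehyde
Product: 8 3-methoxy-4-[(2-methylbut-3-en-2-yl)oxy]benzaldehyde
Conditions: H2 (1 atm), Pd/CaCO3 poisoned with Pb(OAc)2 (Lindlar catalyst), quinoline, EtOAc, rt, stopped after 1 equiv H2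
Reagents that add atoms: none
Why: Lindlar semi-hydrogenation of a terminal alkyne to the vinyl group; the aldehyde and aryl ether are inert to the poisoned catalyst. Reduction before heating avoids the chromene that a propargyl aryl ether would give.

Step 5
Reactants: 8 3-methoxy-4-[(2-methylbut-3-en-2-yl)oxy]benzaldehyde
Product: 10 4-hydroxy-3-methoxy-5-(3-methylbut-2-en-1-yl)benzaldehyde (5-prenylvanillin), via ortho-dienone 9 (not isolated)
Conditions: N,N-diethylaniline, 160 °C
Reagents that add atoms: none
Why: Aromatic Claisen rearrangement: the [3,3] shift joins the terminal CH2 of the 1,1-dimethylallyl ether to the only free ortho carbon, so a normal prenyl group results, and dienone 9 tautomerises to the phenol. The other ortho carbon carries the methoxy group and cannot rearomatise.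

Step 6
Reactants: 10 4-hydroxy-3-methoxy-5-(3-methylbut-2-en-1-yl)benzaldehyde
Product: 11 4-ethenyl-2-methoxy-6-(3-methylbut-2-en-1-yl)phenol
Conditions: Ph3PCH3Br (3 equiv), KOtBu (3 equiv), THF, 0 °C to rt; used promptly
Reagents that add atoms: methyltriphenylphosphonium bromide, C[P+](c1ccccc1)(c1ccccc1)c1ccccc1.[Br-]
Why: Wittig methylenation; the unstabilised ylide is reactive enough for the phenoxide-deactivated aldehyde, and the excess covers the equivalent consumed by the phenol. This is the established way from 4-hydroxybenzaldehydes to 4-vinylphenols.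

Step 7
Reactants: 4 2-hydroxy-4,6-bis(methoxymethoxy)-3,5-bis(3-methylbut-2-en-1-yl)benzaldehyde; 11 4-ethenyl-2-methoxy-6-(3-methylbut-2-en-1-yl)phenol
Product: 14 4-[(2S,4S)-4-methoxy-5,7-bis(methoxymethoxy)-6,8-bis(3-methylbut-2-en-1-yl)-3,4-dihydro-2H-chromen-2-yl]-2-methoxy-6-(3-methylbut-2-en-1-yl)phenol (the 2,4-cis 4-methoxyflavan), via dimethyl acetal 12 (not isolated), via methoxy ortho-quinone methide 13 (not isolated)
Conditions: HC(OMe)3 (2 equiv), (R)-3,3′-bis(2,4,6-triisopropylphenyl)-1,1′-binaphthyl-2,2′-diyl hydrogen phosphate (10 mol %), 5 Å MS, toluene, rt; then 11 (1.3 equiv), −20 °C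
Reagents that add atoms: trimethyl orthoformate, COC(OC)OC
Why: Acid-catalysed exchange with HC(OMe)3 turns 4 into acetal 12, which loses methanol to an O-methyl oxocarbenium conjugated with the ortho phenol, i.e. protonated methide 13, held as an ion pair by the chiral phosphate. The terminal vinyl carbon of 11 attacks the methide carbon (C3–C4) and the ring A phenol oxygen then captures the para-hydroxybenzylic cation (O1–C2), an asynchronous inverse-electron-demand oxa-[4+2] cycloaddition. The closest known reactions are the chiral phosphoric acid-catalysed [4+2] additions of in situ ortho-quinone methides to hydroxystyrenes and the acid-catalysed three-component union of salicylaldehydes, orthoformates and styrenes to 2-aryl-4-alkoxychromans. Ring C closes in the [4+2] mode (O1, C8a, C4a and C4 from 13; C3 and C2 from 11), the last bond forming in the stepwise limit by 6-exo-trig attack of oxygen on the quinone-methide-like C2. C4 is set in the C–C bond formation by the oxocarbenium face that the 3,3′-aryl groups of the catalyst leave open while its phosphoryl oxygen hydrogen-bonds the phenol of 11, and C2 follows in the ring closure cis to C4 through the endo half-chair with both substituents pseudo-equatorial. The step needs chemoselectivity for the vinyl group over three prenyl alkenes, secured by its conjugation with the para hydroxyl and by the hydrogen bond to the catalyst, and regioselectivity, secured because only attack through the terminal carbon gives a stabilised benzylic cation. Enantioselectivity at C2 is the one selectivity carried through to 17, so any trans isomer, which would be antipodal at C2 if it arises from the same C4 face, is removed by chromatography before step 8. The weak acid at low temperature should leave the MOM ethers and prenyl groups untouched.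

Step 8
Reactants: 14 4-[(2S,4S)-4-methoxy-5,7-bis(methoxymethoxy)-6,8-bis(3-methylbut-2-en-1-yl)-3,4-dihydro-2H-chromen-2-yl]-2-methoxy-6-(3-methylbut-2-en-1-yl)phenol
Product: 15 (2S)-2-[4-hydroxy-3-methoxy-5-(3-methylbut-2-en-1-yl)phenyl]-5,7-bis(methoxymethoxy)-6,8-bis(3-methylbut-2-en-1-yl)-3,4-dihydro-2H-chromen-4-ol (mixture of C4 epimers)
Conditions: PPTS (0.2 equiv), acetone/H2O 3:1, 25–40 °C
Reagents that add atoms: water, O
Why: Unimolecular solvolysis: the C4–OMe bond ionises readily because the cation is stabilised by three ring A oxygens (O1, O5, O7), and the large excess of water captures it. C2 is not involved and C4 may scramble, since it is oxidised next; MOM ethers tolerate this weak acid.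

Step 9
Reactants: 15 (2S)-2-[4-hydroxy-3-methoxy-5-(3-methylbut-2-en-1-yl)phenyl]-5,7-bis(methoxymethoxy)-6,8-bis(3-methylbut-2-en-1-yl)-3,4-dihydro-2H-chromen-4-ol
Product: 16 (2S)-2-[4-hydroxy-3-methoxy-5-(3-methylbut-2-en-1-yl)phenyl]-5,7-bis(methoxymethoxy)-6,8-bis(3-methylbut-2-en-1-yl)-2,3-dihydro-4H-chromen-4-one
Conditions: activated MnO2 (15 equiv), CH2Cl2, rt
Reagents that add atoms: none
Why: Heterogeneous MnO2 oxidation of an electron-rich benzylic alcohol, under neutral conditions that leave alkenes, MOM ethers and C2 alone. Both C4 epimers converge on the one ketone.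

Step 10
Reactants: 16 (2S)-2-[4-hydroxy-3-methoxy-5-(3-methylbut-2-en-1-yl)phenyl]-5,7-bis(methoxymethoxy)-6,8-bis(3-methylbut-2-en-1-yl)-2,3-dihydro-4H-chromen-4-one
Product: 17 (2S)-5,7-dihydroxy-2-[4-hydroxy-3-methoxy-5-(3-methylbut-2-en-1-yl)phenyl]-6,8-bis(3-methylbut-2-en-1-yl)-2,3-dihydro-4H-chromen-4-one (CNP0235424.1)
Conditions: HCl (1 M in MeOH), 25–40 °C, monitored and stopped at full conversion
Reagents that add atoms: none
Why: Acid-catalysed acetal exchange passes both MOM groups to methanol, the standard unmasking of prenylated polyhydroxyflavanones. No base is present, so the retro-oxa-Michael pathway is closed, and short exposure at moderate temperature should keep prenyl–phenol cyclisation and C2–O1 ionisation slow.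

## Compound list

1 | 2,4,6-trihydroxybenzaldehyde | O=Cc1c(O)cc(O)cc1O | starting material
2 | prenyl bromide (1-bromo-3-methylbut-2-ene) | CC(C)=CCBr | starting material
3 | 2,4,6-trihydroxy-3,5-bis(3-methylbut-2-en-1-yl)benzaldehyde | O=Cc1c(O)c(CC=C(C)C)c(O)c(CC=C(C)C)c1O | intermediate
4 | 2-hydroxy-4,6-bis(methoxymethoxy)-3,5-bis(3-methylbut-2-en-1-yl)benzaldehyde | O=Cc1c(O)c(CC=C(C)C)c(OCOC)c(CC=C(C)C)c1OCOC | intermediate
5 | vanillin (4-hydroxy-3-methoxybenzaldehyde) | COc1cc(C=O)ccc1O | starting material
6 | 3-chloro-3-methylbut-1-yne | C#CC(C)(C)Cl | starting material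
7 | 3-methoxy-4-[(2-methylbut-3-yn-2-yl)oxy]benzaldehyde | COc1cc(C=O)ccc1OC(C)(C)C#C | intermediate
8 | 3-methoxy-4-[(2-methylbut-3-en-2-yl)oxy]benzaldehyde | COc1cc(C=O)ccc1OC(C)(C)C=C | intermediate
9 | 5-methoxy-3-(3-methylbut-2-en-1-yl)-4-oxocyclohexa-1,5-diene-1-carbaldehyde (racemic ortho-dienone) | O=CC1=CC(CC=C(C)C)C(=O)C(OC)=C1 | intermediate (not isolated)
10 | 4-hydroxy-3-methoxy-5-(3-methylbut-2-en-1-yl)benzaldehyde | COc1cc(C=O)cc(CC=C(C)C)c1O | intermediate
11 | 4-ethenyl-2-methoxy-6-(3-methylbut-2-en-1-yl)phenol | COc1cc(C=C)cc(CC=C(C)C)c1O | intermediate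
12 | 2-(dimethoxymethyl)-3,5-bis(methoxymethoxy)-4,6-bis(3-methylbut-2-en-1-yl)phenol | COC(OC)c1c(O)c(CC=C(C)C)c(OCOC)c(CC=C(C)C)c1OCOC | intermediate (not isolated)
13 | 6-(methoxymethylidene)-3,5-bis(methoxymethoxy)-2,4-bis(3-methylbut-2-en-1-yl)cyclohexa-2,4-dien-1-one (exocyclic geometry not fixed) | COC=C1C(=O)C(CC=C(C)C)=C(OCOC)C(CC=C(C)C)=C1OCOC | intermediate (not isolated)
14 | 4-[(2S,4S)-4-methoxy-5,7-bis(methoxymethoxy)-6,8-bis(3-methylbut-2-en-1-yl)-3,4-dihydro-2H-chromen-2-yl]-2-methoxy-6-(3-methylbut-2-en-1-yl)phenol | COc1cc([C@@H]2C[C@H](OC)c3c(OCOC)c(CC=C(C)C)c(OCOC)c(CC=C(C)C)c3O2)cc(CC=C(C)C)c1O | intermediate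
15 | (2S)-2-[4-hydroxy-3-methoxy-5-(3-methylbut-2-en-1-yl)phenyl]-5,7-bis(methoxymethoxy)-6,8-bis(3-methylbut-2-en-1-yl)-3,4-dihydro-2H-chromen-4-ol (C4 epimers) | COc1cc([C@@H]2CC(O)c3c(OCOC)c(CC=C(C)C)c(OCOC)c(CC=C(C)C)c3O2)cc(CC=C(C)C)c1O | intermediate
16 | (2S)-2-[4-hydroxy-3-methoxy-5-(3-methylbut-2-en-1-yl)phenyl]-5,7-bis(methoxymethoxy)-6,8-bis(3-methylbut-2-en-1-yl)-2,3-dihydro-4H-chromen-4-one | COc1cc([C@@H]2CC(=O)c3c(OCOC)c(CC=C(C)C)c(OCOC)c(CC=C(C)C)c3O2)cc(CC=C(C)C)c1O | intermediate
17 | (2S)-5,7-dihydroxy-2-[4-hydroxy-3-methoxy-5-(3-methylbut-2-en-1-yl)phenyl]-6,8-bis(3-methylbut-2-en-1-yl)-2,3-dihydro-4H-chromen-4-one | COc1cc([C@@H]2CC(=O)c3c(O)c(CC=C(C)C)c(O)c(CC=C(C)C)c3O2)cc(CC=C(C)C)c1O | target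

## Step count and risks

Total step count: 10 (ring A fragment 2 steps, ring B fragment 4 steps, union and end game 4 steps).
Longest linear sequence: 8 steps (steps 3 to 10, from 5 to 17).

Least certain steps:

**Step 7 (key step).** The most likely failure is poor facial selectivity. The O-methyl oxocarbenium has no hydrogen-bond donor of its own and is held by the phosphate only as an ion pair. A heavily stabilised cation also reacts slowly, which gives an achiral background pathway and acid-induced oligomerisation of the hydroxystyrene time to compete. Reversible ionisation of C2–O1 in the adduct would erode the configuration further.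

The fallback sets out from 4 and 11 and gives up catalyst control. The same three-component union is run with Sc(OTf)3 (5 mol %) and HC(OMe)3 in CH2Cl2 to give the racemic 4-methoxyflavan F1 as a mixture of C4 epimers. Solvolysis as in step 8 gives the racemic flavan-4-ol F2, and MnO2 gives the racemic bis-MOM flavanone F3, which has a single stereocentre. Preparative chromatography on a chiral stationary phase then separates 16 from its (2R) antipode F4, and the route is rejoined at 16.

**Step 1.** The most likely failure is loss of material to over-alkylation (geminal diprenylation with dearomatisation), O-alkylation and incomplete reaction, because the phenoxide is ambident and each product is as nucleophilic as its precursor.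

The fallback sets out from 1 and replaces statistical alkylation by cross-coupling. Bis-etherification with MOMCl and K2CO3 gives 2-hydroxy-4,6-bis(methoxymethoxy)benzaldehyde F5. N-Iodosuccinimide (2.1 equiv, MeCN) iodinates its only two free positions to give 2-hydroxy-3,5-diiodo-4,6-bis(methoxymethoxy)benzaldehyde F6. A double Stille coupling with tributyl(3-methylbut-2-en-1-yl)stannane and Pd(PPh3)4 in DMF installs both prenyl groups, and the route is rejoined at 4.

**Step 8.** The most likely failure is ionisation of the wrong bond. The free para hydroxyl of ring B assists cleavage of C2–O1 under the acid that is needed at C4, with loss of configuration at C2. Elimination of the C4 cation to the flav-3-ene and partial loss of MOM are lesser risks.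

The fallback sets out from 14 and deactivates ring B first. Acetylation (Ac2O, pyridine) gives the aryl acetate F7 of the 4-methoxyflavan. The same aqueous solvolysis gives the acetate F8 of the flavan-4-ol. Methanolysis with K2CO3 in MeOH, harmless while C4 is not yet a carbonyl, removes the acetate and rejoins the route at 15.

**Step 9.** The most likely failure is oxidation of the 2,6-disubstituted 4-alkylphenol of ring B to a phenoxyl radical and on to a quinone methide at C2. This can compete because the C4 carbinol is hindered by the peri MOM ether and oxidises slowly.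

The fallback sets out from 15. Phenol-selective acetylation (Ac2O, K2CO3, acetone, 0 °C) gives the acetate F8 of the flavan-4-ol; if the fallback to step 8 is in use, F8 is simply not saponified. Dess–Martin periodinane buffered with NaHCO3 gives the acetate F9 of the bis-MOM flavanone. HCl in MeOH then removes both MOM groups and the acetate in one operation, and the route is rejoined at 17.

## Further compounds

F1 | step 7 | racemic 4-[4-methoxy-5,7-bis(methoxymethoxy)-6,8-bis(3-methylbut-2-en-1-yl)-3,4-dihydro-2H-chromen-2-yl]-2-methoxy-6-(3-methylbut-2-en-1-yl)phenol (C4 epimers) | COc1cc(C2CC(OC)c3c(OCOC)c(CC=C(C)C)c(OCOC)c(CC=C(C)C)c3O2)cc(CC=C(C)C)c1O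
F2 | step 7 | racemic 2-[4-hydroxy-3-methoxy-5-(3-methylbut-2-en-1-yl)phenyl]-5,7-bis(methoxymethoxy)-6,8-bis(3-methylbut-2-en-1-yl)-3,4-dihydro-2H-chromen-4-ol (C4 epimers) | COc1cc(C2CC(O)c3c(OCOC)c(CC=C(C)C)c(OCOC)c(CC=C(C)C)c3O2)cc(CC=C(C)C)c1O
F3 | step 7 | racemic 2-[4-hydroxy-3-methoxy-5-(3-methylbut-2-en-1-yl)phenyl]-5,7-bis(methoxymethoxy)-6,8-bis(3-methylbut-2-en-1-yl)-2,3-dihydro-4H-chromen-4-one | COc1cc(C2CC(=O)c3c(OCOC)c(CC=C(C)C)c(OCOC)c(CC=C(C)C)c3O2)cc(CC=C(C)C)c1O
F4 | step 7 | (2R)-2-[4-hydroxy-3-methoxy-5-(3-methylbut-2-en-1-yl)phenyl]-5,7-bis(methoxymethoxy)-6,8-bis(3-methylbut-2-en-1-yl)-2,3-dihydro-4H-chromen-4-one | COc1cc([C@H]2CC(=O)c3c(OCOC)c(CC=C(C)C)c(OCOC)c(CC=C(C)C)c3O2)cc(CC=C(C)C)c1O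
F5 | step 1 | 2-hydroxy-4,6-bis(methoxymethoxy)benzaldehyde | O=Cc1c(O)cc(OCOC)cc1OCOC
F6 | step 1 | 2-hydroxy-3,5-diiodo-4,6-bis(methoxymethoxy)benzaldehyde | O=Cc1c(O)c(I)c(OCOC)c(I)c1OCOC
F7 | step 8 | 4-[(2S,4S)-4-methoxy-5,7-bis(methoxymethoxy)-6,8-bis(3-methylbut-2-en-1-yl)-3,4-dihydro-2H-chromen-2-yl]-2-methoxy-6-(3-methylbut-2-en-1-yl)phenyl acetate | COc1cc([C@@H]2C[C@H](OC)c3c(OCOC)c(CC=C(C)C)c(OCOC)c(CC=C(C)C)c3O2)cc(CC=C(C)C)c1OC(C)=O
F8 | step 8 | 4-[(2S)-4-hydroxy-5,7-bis(methoxymethoxy)-6,8-bis(3-methylbut-2-en-1-yl)-3,4-dihydro-2H-chromen-2-yl]-2-methoxy-6-(3-methylbut-2-en-1-yl)phenyl acetate (C4 epimers) | COc1cc([C@@H]2CC(O)c3c(OCOC)c(CC=C(C)C)c(OCOC)c(CC=C(C)C)c3O2)cc(CC=C(C)C)c1OC(C)=O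
F9 | step 9 | 4-[(2S)-5,7-bis(methoxymethoxy)-6,8-bis(3-methylbut-2-en-1-yl)-4-oxo-3,4-dihydro-2H-chromen-2-yl]-2-methoxy-6-(3-methylbut-2-en-1-yl)phenyl acetate | COc1cc([C@@H]2CC(=O)c3c(OCOC)c(CC=C(C)C)c(OCOC)c(CC=C(C)C)c3O2)cc(CC=C(C)C)c1OC(C)=O
A1 | alternative 1 | 3,5-bis(methoxymethoxy)-2,4-bis(3-methylbut-2-en-1-yl)-6-(trimethylsilyl)phenyl trifluoromethanesulfonate | C[Si](C)(C)c1c(OCOC)c(CC=C(C)C)c(OCOC)c(CC=C(C)C)c1OS(=O)(=O)C(F)(F)F
A2 | alternative 1 | (3R)-3-[(tert-butyldimethylsilyl)oxy]-3-[3-methoxy-4-(methoxymethoxy)-5-(3-methylbut-2-en-1-yl)phenyl]propanoic acid | COc1cc([C@H](O[Si](C)(C)C(C)(C)C)CC(=O)O)cc(CC=C(C)C)c1OCOC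
A3 | alternative 1 | (3R)-3-[(tert-butyldimethylsilyl)oxy]-1-[2-hydroxy-4,6-bis(methoxymethoxy)-3,5-bis(3-methylbut-2-en-1-yl)phenyl]-3-[3-methoxy-4-(methoxymethoxy)-5-(3-methylbut-2-en-1-yl)phenyl]propan-1-one | COc1cc([C@H](O[Si](C)(C)C(C)(C)C)CC(=O)c2c(OCOC)c(CC=C(C)C)c(OCOC)c(CC=C(C)C)c2O)cc(CC=C(C)C)c1OCOC
A4 | alternative 2 | racemic 2-[3-methoxy-4-(methoxymethoxy)-5-(3-methylbut-2-en-1-yl)phenyl]-5,7-bis(methoxymethoxy)-4-methylidene-6,8-bis(3-methylbut-2-en-1-yl)-4H-1,3-benzodioxine | C=C1OC(c2cc(OC)c(OCOC)c(CC=C(C)C)c2)Oc2c1c(OCOC)c(CC=C(C)C)c(OCOC)c2CC=C(C)C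
A5 | alternative 2 | (2S)-2-[3-methoxy-4-(methoxymethoxy)-5-(3-methylbut-2-en-1-yl)phenyl]-5,7-bis(methoxymethoxy)-6,8-bis(3-methylbut-2-en-1-yl)-2,3-dihydro-4H-chromen-4-one | COc1cc([C@@H]2CC(=O)c3c(OCOC)c(CC=C(C)C)c(OCOC)c(CC=C(C)C)c3O2)cc(CC=C(C)C)c1OCOC
A6 | alternative 3 | methyl 4-{(2S)-2-[3-methoxy-4-(methoxymethoxy)-5-(3-methylbut-2-en-1-yl)phenyl]-4-oxo-3,4-dihydro-2H-pyran-6-yl}-2-(3-methylbut-2-en-1-yl)-3-oxo-7-methyloct-6-enoate (chain methines unassigned) | COC(=O)C(CC=C(C)C)C(=O)C(CC=C(C)C)C1=CC(=O)C[C@@H](c2cc(OC)c(OCOC)c(CC=C(C)C)c2)O1
A7 | alternative 3 | (2S)-5,7-dihydroxy-2-[3-methoxy-4-(methoxymethoxy)-5-(3-methylbut-2-en-1-yl)phenyl]-6,8-bis(3-methylbut-2-en-1-yl)-2,3-dihydro-4H-chromen-4-one | COc1cc([C@@H]2CC(=O)c3c(O)c(CC=C(C)C)c(O)c(CC=C(C)C)c3O2)cc(CC=C(C)C)c1OCOC
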